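Read Thursday's run as a count of turnovers before any number is quoted for the new flask.

- Thursday's: left-handed substrate 0.30 M; right-handed substrate 0.30 M; reagent 0.60 M (fed, over 3.0 h); free catalyst 0.41 mM; run made earlier; the fed solution adds 0.25 times the starting volume
- flask: left-handed substrate 0.30 M; reagent 0.600 M (fed, over 3.0 h); free catalyst 0.27 mM; right-handed substrate 0.30 M; time 6.0 d; the fed solution adds 0.25 times the starting volume

Thursday's run (percent of the left-handed substrate and right-handed substrate together charged)

| time / h | left-handed substrate / % | right-handed substrate / % | left-handed product / % |
|---|---|---|---|
| 4.00 | 48.3 | 50.0 | 1.9 |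
| 10.0 | 46.7 | 49.7 | 2.8 |
| 20.0 | 45.6 | 48.8 | 4.0 |
| 30.0 | 45.2 | 49.7 | 5.0 |
| 40.0 | 44.7 | 50.0 | 4.8 |

(scatter of a reading: 0.5 percentage points)

- part of the left-handed substrate and right-handed substrate charged together that has reacted at 6.0 d
- excess of left-handed product over right-handed product in the product at 6.0 d
- excess of right-handed substrate over left-handed substrate among what is left of the two at 6.0 d

- free catalyst is single-handed; left-handed substrate and right-handed substrate are mirror images of each other, charged as a racemate, each of them at the stated concentration
- charges are per starting volume, the dose included; the dosed solution carries all of it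
- an excess is below zero if the other one leads
- no earlier run changes the charge of free catalyst; that part of a forecast is a guess

Conversion of the two substrates together in Thursday's run reaches 3.60% by 10.0 h, then gains 0.2 percentage points from 30.0 h to 40.0 h, a late gain smaller than the scatter of 0.5 points. Left-handed substrate still stands at 44.7% in that run, so the stall reads as a loss of free catalyst. The last two readings give 76.1 for substrate consumed per catalyst charged, the catalyst yield, known in the trade as the turnover number.

Your hunch of a dying catalyst fits this reading. At the same yield the reckoning offered here puts the new flask, with 0.27 mM of free catalyst, at 3.42% conversion, an estimate that remains a guess about catalyst load. The forecast argues “The plateau should then scale with catalyst load” and stands higher than this reckoning: 3.9% conversion, 87% product excess and 3.5% substrate excess.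

The flask gives 7.01% conversion, 80.1% product excess and 6.04% substrate excess.

    free catalyst → spent catalyst A (k = 0.0440 h⁻¹)
    reagent + free catalyst + right-handed substrate → free catalyst + right-handed product (k = 9.60 L² mol⁻² h⁻¹)
    2 free catalyst → spent catalyst B (k = 65.0 L mol⁻¹ h⁻¹)
    free catalyst ⇌ dormant form (K = 2.60, k = 0.0670 h⁻¹)
    reagent + free catalyst + left-handed substrate → free catalyst + left-handed product (k = 92.0 L² mol⁻² h⁻¹)

The flask's yield is 94.7 at 1.50 d, above Thursday's reading, and 156 at 6.0 d, twice that reading. The neighbouring flask, with 1.0 M of reagent, has a yield of 250 at 6.0 d, which is 1.60 times the flask's for 1.67 times the reagent. At 6.0 d the neighbouring flask holds 69.5% of its catalyst as spent catalyst A, against 69.5% in the flask. Its conversion is 11.2%, and its product excess is 79.3%.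

(The runs come from a simulation with made-up constants, and the scatter is random.)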